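One percentage point here is one hundredth of left-handed and right-handed substrate taken together, and the examination asks how many such points a charge of solid reagent can pay for.

all flasks: left-handed substrate 0.066 M; right-handed substrate 0.066 M; catalyst 0.13 mol%
- east: solid reagent 0.70 equiv; temperature −15 °C; run made earlier
- north-east: solid reagent 2.7 equiv; temperature 15 °C; run made earlier
- dawn: solid reagent 1.00 equiv; at −10 °C until 3.0 h, from then on at 40 °C; time 15 h
- summer: solid reagent 3.00 equiv; at −10 °C throughout; time 15 h

- east (time / h: left-handed product / %, left-handed substrate / %): 3.00: 9.1, 40.9; 6.00: 13.3, 36.1; 10.0: 14.7, 31.7; 12.0: 17.2, 30.4; 15.0: 16.5, 31.3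
- north-east (time / h: left-handed product / %, left-handed substrate / %): 0.417: 2.9, 47.8; 0.667: 5.7, 43.0; 1.33: 12.5, 33.9; 2.50: 21.6, 22.4; 4.00: 29.9, 12.6

(each reading ± 1 percentage point)

- which one finishes higher in amount of left-handed product, in percent of the left-handed substrate and right-handed substrate together charged ("neither" within 2 percentage points) (dawn / summer / neither)
- amount of left-handed product at the end, in percent of the left-handed substrate and right-handed substrate together charged, dawn
- amount of left-handed product at the end, in percent of the left-handed substrate and right-handed substrate together charged, summer

- catalyst is single-handed; left-handed substrate and right-handed substrate are mirror images of each other, charged as a racemate, each of them at the stated concentration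
- as a solid, counted per litre of solution: solid reagent
- at the start none of the solid reagent is in solution

What is an equivalent in these flasks? It is counted on the left-handed substrate, which is half of the racemate. If one unit of solid reagent converts one unit of substrate, half the equivalents, read in points, gives the reagent budget: the points of both substrates together that the charge can convert. This is the limiting-reagent reckoning, and dawn's budget is 50.0 %.

Does the east run allow it? Its budget is 35.0 %, and at 15.0 h its left-handed substrate reads a loss of 18.7 %, about half of that budget.

And the weak spot: who takes the rest? No reading shows the right-handed substrate, so I carry the east share over to dawn, which gives a left-handed loss of 26.7 %. The north-east run, at its last reading, shows 0.799 of product per point of left-handed substrate lost. My own figure for dawn is therefore about 21.3 %.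

What about summer? Its budget of 150 % exceeds the flask's 100 points, so it sets no ceiling there. The east run read 9.1 % of left-handed product at 3.00 h and −15 °C; summer is warmer, at −10 °C, and runs for 15 h, so I expect summer to finish higher than dawn.

The forecast chooses dawn, with 35 % for dawn and 30 % for summer, holding that in dawn “the remaining reagent consumes the remaining” substrate while hot. On dawn, my figure is lower than the forecast's.

The flasks give summer as the higher, with 25.0 % for dawn and 29.7 % for summer.

    partner + catalyst + left-handed substrate → catalyst + left-handed product (k = 546 L² mol⁻² min⁻¹, Ea = 36.0 kJ mol⁻¹)
    partner + catalyst + right-handed substrate → catalyst + right-handed product (k = 192 L² mol⁻² min⁻¹, Ea = 43.0 kJ mol⁻¹)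
    solid reagent ⇌ partner, rate k3*(cs3 - [partner]) while solid is left; crystals form when [partner] > cs3 (solubility = 35.0 mM, k = 0.0645 min⁻¹)
    left-handed product ⇌ right-handed product (k = 0.00208 min⁻¹, Ea = 88.0 kJ mol⁻¹)
    (constants at −10 °C)

Dawn ends with 25.0 % of left-handed product and 25.0 % of right-handed product, together 50.0 %, which equals its budget of 50.0 %, and its solid reagent stands at 0 %. The neighbouring flask is dawn with 0.400 equiv of solid reagent, so its budget is 20.0 %. It ends with its solid reagent at 0 %, with 10.0 % of right-handed product and 10.0 % of left-handed product, together 20.0 %.

The data were computed with constants of no real substance, noise included.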